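Flavanone numbering (O1, C2–C4, C4a, C5–C8, C8a) is used for atoms throughout.

## Retrosynthetic overview
1. Flowerine ⇒ (2S)-5,7-diol. The last step is a 7-O-methylation; the chelated 5-OH stays free.
2. Diol ⇒ rings C and A both closed in one flask around a single carbon, C8a. The partners are an acyclic (S)-silyloxy β,β-dichlorovinyl ketone (ring B, C2–C4, C4a, C8a) and a prenylated dioxinone silyl dienolate (C5–C8).
3. Order in that flask: C8–C8a bond, then O1–C8a (ring C, pyranone), then dioxinone retro-[4+2] and dienylketene closure C4a–C5 (ring A). Ring B is bought.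
4. C2, the only stereocentre, comes from a catalytic asymmetric Mukaiyama aldol on anisaldehyde. Its C–O bond is never broken afterwards.
5. Building blocks: acetyl chloride with vinylidene chloride, and the diketene–acetone adduct with prenyl bromide.

Assumption: the (S)-tryptophan oxazaborolidinone is taken to attack the Re face of aryl aldehydes (R aldols), so its (R)-antipode is used; the sense is checked by chiral HPLC on 7 and the other antipode is used if needed.

## Route

Step 1
Reactants: 1 acetyl chloride; 2 1,1-dichloroethene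
Product: 4 4,4-dichlorobut-3-en-2-one, via 4,4,4-trichlorobutan-2-one 3 (not isolated)
Conditions: AlCl3 (1.05 equiv), CH2Cl2, 0 °C → rt; ice; aq. Na2CO3, steam distillation
Reagents that add atoms: none
Why: Kondakov-type Friedel–Crafts acylation of the alkene puts the acylium on CH2 and chloride on the CCl2 cation, and the acidic α-H of 3 then allows E1cB loss of HCl to the conjugated ketone; no stereocentre is formed.

Step 2
Reactants: 4 4,4-dichlorobut-3-en-2-one; 5 4-methoxybenzaldehyde
Product: 7 (S)-1,1-dichloro-5-(4-methoxyphenyl)-5-(trimethylsilyloxy)pent-1-en-3-one, via dichlorodienyl silyl ether 6 (not isolated)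
Conditions: (i) TMSOTf, i-Pr2NEt, Et2O, −10 °C, pentane extraction; (ii) 5, oxazaborolidinone from (R)-N-Ts-tryptophan/n-BuB(OH)2 (20 mol %), EtCN, −78 °C; pH 7 buffer
Reagents that add atoms: trimethylsilyl triflate, C[Si](C)(C)OS(=O)(=O)C(F)(F)F
Why: Only the methyl group can be enolised, and the oxazaborolidinone-catalysed Mukaiyama aldol reaction (known for terminal TMS enol ethers of methyl ketones and for 2-silyloxydienes with aryl aldehydes, open aldol pathway with silyl transfer) adds 6 to the Si face of 5, which sets C2 as S.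

Step 3
Reactants: 8 2,2,6-trimethyl-4H-1,3-dioxin-4-one; 9 prenyl bromide (1-bromo-3-methylbut-2-ene)
Product: 11 {[2,2-dimethyl-6-(4-methylpent-3-en-1-ylidene)-6H-1,3-dioxin-4-yl]oxy}trimethylsilane (E/Z mixture), via prenylated dioxinone 10 (not isolated)
Conditions: LDA, THF–DMPU, −78 °C, then 9 (0.95 equiv), → −20 °C; recool to −78 °C, LDA, then TMSCl, → 0 °C; pentane, filtration, concentration
Reagents that add atoms: chlorotrimethylsilane, C[Si](C)(C)Cl
Why: γ-Alkylation of the dioxinone lithium dienolate with allylic bromides is established, and a second γ-deprotonation with O-silylation gives the vinylogous silyl ketene acetal, whose alkene geometry is irrelevant because that carbon becomes aromatic C8.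

Step 4 (key step)
Reactants: 7 (S)-1,1-dichloro-5-(4-methoxyphenyl)-5-(trimethylsilyloxy)pent-1-en-3-one; 11 prenylated dioxinone silyl dienolate
Product: 15 (2S)-5,7-dihydroxy-2-(4-methoxyphenyl)-8-(3-methylbut-2-en-1-yl)-2,3-dihydro-4H-chromen-4-one, via chloroenone 12 (not isolated), via pyranone-dioxinone 13 (not isolated), via acylketene 14 (not isolated)
Conditions: TMSOTf (10 mol %), CH2Cl2, −78 → −20 °C; 2,6-di-tert-butyl-4-methylpyridine (15 mol %); PhMe (to 0.01 M), distil off CH2Cl2 and TMSCl, 110 °C, 1 h
Reagents that add atoms: none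
Why: Proposed new method: the CCl2 carbon serves as a vinylogous phosgene, so TMSOTf-activated 7 takes up the γ-carbon of 11 (vinylogous Mukaiyama–Michael addition, loss of TMSCl, 12), the silyl ether oxygen then displaces the second chloride by 6-endo addition–elimination (TMSCl, 13, ring C, C2–O bond untouched so S is kept), and heating triggers the dioxinone retro-[4+2] to acylketene 14, whose usual collapse to a 2-pyrone is impossible because the C8a oxygen is already alkylated, so its enol (a dienylketene) closes C4a–C5 by 6π electrocyclisation and tautomerises to ring A; the closest known reactions are γ-acylation of dioxinone dienolates with acid chlorides, dioxinone thermolysis–aromatisation to resorcylates, and the last stage of the Danheiser benzannulation.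

Step 5
Reactants: 15 (2S)-5,7-dihydroxy-2-(4-methoxyphenyl)-8-prenylchroman-4-one
Product: 16 Flowerine, (2S)-5-hydroxy-7-methoxy-2-(4-methoxyphenyl)-8-(3-methylbut-2-en-1-yl)-2,3-dihydro-4H-chromen-4-one
Conditions: MeOH (1.2 equiv), PPh3, DIAD, THF, 0 °C → rt
Reagents that add atoms: methanol, CO
Why: Mitsunobu etherification alkylates only the acidic free 7-OH because the 5-OH is hydrogen-bonded to C4=O, and the near-neutral medium avoids base-induced retro-oxa-Michael racemisation of C2.

## Compound list
1 | acetyl chloride | CC(=O)Cl | starting material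
2 | 1,1-dichloroethene | C=C(Cl)Cl | starting material
3 | 4,4,4-trichlorobutan-2-one | CC(=O)CC(Cl)(Cl)Cl | intermediate
4 | 4,4-dichlorobut-3-en-2-one | CC(=O)C=C(Cl)Cl | intermediate
5 | 4-methoxybenzaldehyde | COc1ccc(C=O)cc1 | starting material
6 | [(4,4-dichlorobuta-1,3-dien-2-yl)oxy]trimethylsilane | C=C(O[Si](C)(C)C)C=C(Cl)Cl | intermediate
7 | (S)-1,1-dichloro-5-(4-methoxyphenyl)-5-(trimethylsilyloxy)pent-1-en-3-one | COc1ccc([C@@H](O[Si](C)(C)C)CC(=O)C=C(Cl)Cl)cc1 | intermediate
8 | 2,2,6-trimethyl-4H-1,3-dioxin-4-one | CC1=CC(=O)OC(C)(C)O1 | starting material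
9 | prenyl bromide | CC(C)=CCBr | starting material
10 | 2,2-dimethyl-6-(4-methylpent-3-en-1-yl)-4H-1,3-dioxin-4-one | CC(C)=CCCC1=CC(=O)OC(C)(C)O1 | intermediate
11 | {[2,2-dimethyl-6-(4-methylpent-3-en-1-ylidene)-6H-1,3-dioxin-4-yl]oxy}trimethylsilane (E/Z mixture) | CC(C)=CCC=C1C=C(O[Si](C)(C)C)OC(C)(C)O1 | intermediate
12 | 6-[(7S)-3-chloro-7-(4-methoxyphenyl)-1-(2-methylprop-1-en-1-yl... i.e. β-chloroenone: ArCH(OTMS)CH2C(O)CH=C(Cl)CH(prenyl)-dioxinone (alkene and C8 mixtures) | COc1ccc([C@@H](O[Si](C)(C)C)CC(=O)C=C(Cl)C(CC=C(C)C)C2=CC(=O)OC(C)(C)O2)cc1 | intermediate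
13 | 6-{1-[(2S)-2-(4-methoxyphenyl)-4-oxo-3,4-dihydro-2H-pyran-6-yl]-4-methylpent-3-en-1-yl}-2,2-dimethyl-4H-1,3-dioxin-4-one (C8 epimers) | COc1ccc([C@@H]2CC(=O)C=C(C(CC=C(C)C)C3=CC(=O)OC(C)(C)O3)O2)cc1 | intermediate
14 | acylketene: 4-[(2S)-2-(4-methoxyphenyl)-4-oxo-3,4-dihydro-2H-pyran-6-yl]-7-methylocta-1,6-diene-1,3-dione | COc1ccc([C@@H]2CC(=O)C=C(C(CC=C(C)C)C(=O)C=C=O)O2)cc1 | intermediate
15 | (2S)-5,7-dihydroxy-2-(4-methoxyphenyl)-8-(3-methylbut-2-en-1-yl)chroman-4-one | COc1ccc([C@@H]2CC(=O)c3c(O)cc(O)c(CC=C(C)C)c3O2)cc1 | intermediate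
16 | Flowerine, (2S)-5-hydroxy-7-methoxy-2-(4-methoxyphenyl)-8-(3-methylbut-2-en-1-yl)chroman-4-one | COc1ccc([C@@H]2CC(=O)c3c(O)cc(OC)c(CC=C(C)C)c3O2)cc1 | target

## Step count and risks
Total steps: 5. Longest linear sequence: 4 (steps 1, 2, 4, 5); step 3 is convergent.

**1. Step 4.**
Risks:
- TMSOTf may ionise the p-methoxybenzylic C–O bond or reverse the aldol, which would erode the ee.
- The hindered γ-carbon of 11 may add slowly to the CCl2 terminus.
- If ring C is not closed before heating, the ketene closes onto the C–Cl carbon and gives an aryl chloride.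

The fallback sets out from 7 (and 9) and comes back at 16. Ring C is closed alone, and ring A is then made by a cycloaddition that brings the 7-OMe with it. CsF in MeCN at 0 °C desilylates 7, and the alkoxide closes to (S)-6-chloro-2-(4-methoxyphenyl)-2,3-dihydro-4H-pyran-4-one F1, which is isolated. Separately, the dianion of methyl acetoacetate (NaH, n-BuLi) is alkylated with 9 to methyl 7-methyl-3-oxooct-6-enoate F2. Trimethyl orthoformate with catalytic H2SO4 gives methyl (E)-3-methoxy-7-methylocta-2,6-dienoate F3. LDA/TMSCl then gives the Brassard-type diene [(1,3-dimethoxy-7-methylocta-1,3,6-trien-1-yl)oxy]trimethylsilane F4. F1 and F4 are heated in toluene with 2,6-lutidine. The nucleophilic diene terminus bonds to C8a, the adduct loses HCl through its acidic C4a–H and then loses MeOSiMe3, and 16 forms directly, so step 5 is not needed.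

**2. Step 2.**
Risks:
- 6 is a weak nucleophile and 5 a weak electrophile.
- The ee may stay near 90 %; in the main route it would be raised by recrystallising 15.

The fallback sets out from 4 and 5 and comes back at 7. It uses reagent control through a boron enolate instead of catalytic silyl enol ether chemistry. Compound 4 is enolised with i-Pr2NEt and the Ipc2BCl antipode that attacks the Si face. The enol borinate adds to 5 through a closed transition state. Diethanolamine work-up gives (S)-1,1-dichloro-5-hydroxy-5-(4-methoxyphenyl)pent-1-en-3-one F5. F5 is recrystallised to raise the ee and silylated (TMSCl, imidazole) to 7.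

**3. Step 3.**
Risks:
- α-Alkylation or double alkylation of the dienolate.
- Incomplete second deprotonation.
- A labile product.

The fallback sets out from 9 and comes back at 14. It uses a different ketene precursor. The dianion of tert-butyl acetoacetate is alkylated with 9 to tert-butyl 7-methyl-3-oxooct-6-enoate F6. TMSOTf/Et3N (2.2 equiv) gives the Chan-type diene 1-tert-butoxy-7-methyl-1,3-bis(trimethylsilyloxy)octa-1,3,6-triene F7. F7 takes the place of 11 in the cold part of step 4. After a bicarbonate wash this gives tert-butyl 4-[(2S)-2-(4-methoxyphenyl)-4-oxo-3,4-dihydro-2H-pyran-6-yl]-7-methyl-3-oxooct-6-enoate F8. Heating F8 in toluene expels tert-butanol and gives the same acylketene 14, which closes to 15.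

## Further compounds
F1 | step 4 | (S)-6-chloro-2-(4-methoxyphenyl)-2,3-dihydro-4H-pyran-4-one | COc1ccc([C@@H]2CC(=O)C=C(Cl)O2)cc1
F2 | step 4 | methyl 7-methyl-3-oxooct-6-enoate | CC(C)=CCCC(=O)CC(=O)OC
F3 | step 4 | methyl (E)-3-methoxy-7-methylocta-2,6-dienoate | COC(=O)/C=C(/OC)CCC=C(C)C
F4 | step 4 | [(1,3-dimethoxy-7-methylocta-1,3,6-trien-1-yl)oxy]trimethylsilane | COC(O[Si](C)(C)C)=CC(OC)=CCC=C(C)C
F5 | step 2 | (S)-1,1-dichloro-5-hydroxy-5-(4-methoxyphenyl)pent-1-en-3-one | COc1ccc([C@@H](O)CC(=O)C=C(Cl)Cl)cc1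
F6 | step 3 | tert-butyl 7-methyl-3-oxooct-6-enoate | CC(C)=CCCC(=O)CC(=O)OC(C)(C)C
F7 | step 3 | 1-tert-butoxy-7-methyl-1,3-bis(trimethylsilyloxy)octa-1,3,6-triene | CC(C)=CCC=C(O[Si](C)(C)C)C=C(O[Si](C)(C)C)OC(C)(C)C
F8 | step 3 | tert-butyl 4-[(2S)-2-(4-methoxyphenyl)-4-oxo-3,4-dihydro-2H-pyran-6-yl]-7-methyl-3-oxooct-6-enoate | COc1ccc([C@@H]2CC(=O)C=C(C(CC=C(C)C)C(=O)CC(=O)OC(C)(C)C)O2)cc1
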